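Follow one molecule of E through each flask and ask, at each moment, by which exit it leaves.

    E + X ⇌ E.X (K1 = 190 /M, k1 = 1.0 /M/h)
    E → Z (k2 = 0.11 /h)
    2 E → E2 (k3 = 2.3 /M/h)

common to all: time 8.0 h
- Thursday's: E 0.10 M; X 0.250 M (fed, over 40 min); all else is in the flask from the start; the feed brings no volume worth counting
- Sunday's: E 0.10 M (fed, over 6.0 h); X 0.250 M; all else is in the flask from the start; the feed brings no volume worth counting
- Tuesday's: E 0.10 M; X 0.250 M (fed, over 6.0 h); all else is in the flask from the start; the feed brings no volume worth counting
- Friday's: E 0.10 M; X 0.250 M; everything together at the start

1. the best flask by amount of E.X, in percent of the E charged; "all alike" if 1.5 percentage points covers them all (Thursday's / Sunday's / Tuesday's / Friday's / all alike)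
2. amount of E.X at the end, in percent of the E charged, Thursday's
3. amount of E.X at the end, in percent of the E charged, Sunday's
4. amount of E.X at the end, in percent of the E charged, Tuesday's
5. amount of E.X at the end, in percent of the E charged, Friday's

- a species is counted by the E in it: one E2 counts as two
- two of one species on the left: rate k times its square, two consumed each time
- run time (Thursday's): 8.0 h

A molecule of E has three exits, each with a rate per molecule. Capture by X runs at 0.250 /h with [X] as charged, decay to Z at 0.11 /h, and dimerisation at 0.460 /h with [E] as charged, falling in proportion to [E]. In Friday's flask capture therefore opens with 30.5% of the traffic. That cannot stand for the run, since the share climbs towards 69.4% as [E] falls. Averaged over the falling [E], with [X] held, it gives 44.7%. But [X] is not held: that much E.X leaves [X] at 0.205 M, and the same average at that [X] gives 40.2%, the lower estimate for Friday's. Both figures take the binding as one-way and count no E left over at the end.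

In Sunday's flask the feed sets [E] instead. Feed and exits balance at 0.0327 M, and that gives 49.0% as the capture share, the capture rate over the sum of the three exits at that moment, a selectivity. The balance needs time to form, but its 1.51 h is shorter than the feed, so the figure holds for most of the run. Some E remains at the end, about 11.8% of the charge, which brings Sunday's to 43.2%. The fall in [X] counts against this figure too, so the reckoning cannot part Sunday's from Friday's.

Tuesday's flask starves capture. Dimerisation alone takes 2.17 h to bring [E] from 0.10 M to 0.0500 M, and by then the feed has brought 0.0906 M of X even if none were used, so at that [E] the share is 21.0%. Thursday's feed ends sooner than that, which puts it a little under Friday's.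

The forecast reads 37% for Thursday's, 45.5% for Sunday's, 17% for Tuesday's and 41% for Friday's, and names Sunday's, since “feeding E slowly keeps its concentration low and favours capture by X”. Its Sunday's figure stands above this reckoning's.

Sunday's is best at 42.0%, with Thursday's at 35.5%, Tuesday's at 19.1% and Friday's at 39.9%. At 8.00 h Sunday's flask still holds 14.5% as E, and 49.0% of the remainder is 41.9%. In the neighbour of Sunday's with 0.15 M of X, the odds of capture shrink with [X] by a factor 0.600, the other exits held, so the share becomes 36.6%, and with 18.7% left as E that is 29.8%. That flask holds 28.3% of E.X.

The numbers of this flask are those of an exercise; the flask was simulated.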